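**Retrosynthetic overview**

- Labels: C1 is the enol-ether carbon; C2 and C3 are the CH and CH2 of the dihydrofuran; C4 is the O- and CH3-bearing quaternary carbon; C5=C6 is the ylidene alkene (C6 on the lactone oxygen); C7=C11 is the butenolide alkene; C8 is the methacrylate carbon; C9 is its CH2 neighbour; C10 is the tertiary carbinol; C12 is the lactone carbonyl; C13 is the acetoxymethyl carbon.
- Feature used: in the 2,3-dihydrofuran ring O–C1=C2–C3–C4, C1 lies between the ring oxygen and carbinol C10. C1=C2 is therefore the carbonyl–olefin metathesis product of an ester that links a C1/C10/C9/C8 acid to the C4 tertiary homoallylic alcohol, and both quaternary centres (C4, C10) are in place before the ring exists.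
- Disconnections, target backwards: C13 acetate; C5=C6 by intramolecular vinylogous aldol condensation of the butenolide onto a C5 aldehyde (closes the ten-membered carbocycle C1–C10, alkene geometry enforced by the ring); C8 methacrylate, C8 configuration by CBS reduction, C7–C8 by Nozaki–Hiyama–Kishi coupling of a 4-bromobutenolide with a C8 aldehyde; C1=C2 by titanium-alkylidene olefinic ester cyclisation; ester from an (R)-lactic acid-derived tertiary alcohol and an (R)-citramalic acid-derived acyl fluoride.
- Order of ring formation: dihydrofuran (step 12), then the preformed butenolide is attached (step 20), then the ten-membered carbocycle (step 26).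

Key step: step 12

Remark: the C8 oxygen is carried as a benzyl ether, removed reductively, because oxidative removal of a p-methoxybenzyl ether would endanger the dihydrofuran. All dihydrofuran-containing compounds are worked up and chromatographed under basic buffering. The coupling product of step 20 is carried as both C8 epimers until step 22 fixes that centre.

**Route**

Step 1
Reactants: 1 (R)-lactic acid; 2 pivalaldehyde
Product: 3 (2R,5R)-2-tert-butyl-5-methyl-1,3-dioxolan-4-one
Conditions: p-TsOH (cat.), H2SO4 (cat.), pentane, reflux (water separator); crystallisation from pentane/Et2O, −78 °C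
Reagents that add atoms: none
Why: Acid-catalysed acetalisation of the α-hydroxy acid gives the dioxolanone, and the new acetal centre should settle mainly in the cis (2R,5R) form under thermodynamic control, which crystallisation purifies (first stage of self-regeneration of stereocentres).

Step 2
Reactants: 3 (2R,5R)-2-tert-butyl-5-methyl-1,3-dioxolan-4-one; 4 allyl bromide
Product: 6 (2R,5S)-5-allyl-2-tert-butyl-5-methyl-1,3-dioxolan-4-one, via lithium enolate 5 (not isolated)
Conditions: LiN(iPr)2, THF, −78 °C; then allyl bromide, −78 → −30 °C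
Reagents that add atoms: none
Why: Enolate alkylation in which the tert-butyl group on the acetal carbon should shield one face of the planar enolate, so that allyl bromide enters trans to it, takes the place of the original hydrogen and sets the quaternary centre C4 with retention.

Step 3
Reactants: 6 (2R,5S)-5-allyl-2-tert-butyl-5-methyl-1,3-dioxolan-4-one
Product: 7 (S)-2-methylpent-4-ene-1,2-diol
Conditions: LiAlH4, Et2O, 0 °C → rt
Reagents that add atoms: none
Why: Hydride reduction of the lactone-type carbonyl and of the pivalaldehyde released from the acetal gives the diol and neopentyl alcohol without touching the quaternary centre.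

Step 4
Reactants: 7 (S)-2-methylpent-4-ene-1,2-diol
Product: 8 (S)-2-methyl-1-(triisopropylsilyloxy)pent-4-en-2-ol
Conditions: iPr3SiCl, imidazole, CH2Cl2, 0 °C → rt
Reagents that add atoms: triisopropylsilyl chloride, CC(C)[Si](Cl)(C(C)C)C(C)C
Why: Silylation with a bulky silyl chloride should take only the primary hydroxyl (C5–OH) and leave the tertiary C4–OH free for esterification.

Step 5
Reactants: 9 (R)-citramalic acid
Product: 10 2-[(4R)-2,2,4-trimethyl-5-oxo-1,3-dioxolan-4-yl]acetic acid
Conditions: 2,2-dimethoxypropane, p-TsOH (cat.), rt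
Reagents that add atoms: 2,2-dimethoxypropane, COC(C)(C)OC
Why: Acid-catalysed acetonide formation should close the five-membered dioxolanone on the tertiary α-hydroxy acid, masking C1 and the C10 oxygen in one operation and leaving the C8 carboxyl free; the purchased C10 centre is not involved.

Step 6
Reactants: 10 2-[(4R)-2,2,4-trimethyl-5-oxo-1,3-dioxolan-4-yl]acetic acid
Product: 11 (5R)-5-(2-hydroxyethyl)-2,2,5-trimethyl-1,3-dioxolan-4-one
Conditions: BH3·SMe2, THF, 0 °C → rt; MeOH quench
Reagents that add atoms: none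
Why: Borane reduces the free carboxylic acid through its acyloxyborane much faster than the dioxolanone carbonyl, so only C8 is taken to the alcohol.

Step 7
Reactants: 11 (5R)-5-(2-hydroxyethyl)-2,2,5-trimethyl-1,3-dioxolan-4-one
Product: 12 (5R)-5-[2-(benzyloxy)ethyl]-2,2,5-trimethyl-1,3-dioxolan-4-one
Conditions: benzyl 2,2,2-trichloroacetimidate, TfOH (cat.), CH2Cl2/cyclohexane, 0 °C
Reagents that add atoms: benzyl 2,2,2-trichloroacetimidate, N=C(OCc1ccccc1)C(Cl)(Cl)Cl
Why: Acid-catalysed imidate benzylation avoids an alkoxide that would translactonise onto the dioxolanone, and benzyl is chosen because it can later be removed reductively beside the enol ether.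

Step 8
Reactants: 12 (5R)-5-[2-(benzyloxy)ethyl]-2,2,5-trimethyl-1,3-dioxolan-4-one
Product: 13 (R)-4-(benzyloxy)-2-hydroxy-2-methylbutanoic acid
Conditions: LiOH, THF/H2O, 0 °C → rt; HCl to pH 3
Reagents that add atoms: lithium hydroxide, [Li+].[OH-]
Why: Saponification of the dioxolanone (an activated ester) releases the α-hydroxy acid and acetone without touching the benzyl ether or the quaternary centre.

Step 9
Reactants: 13 (R)-4-(benzyloxy)-2-hydroxy-2-methylbutanoic acid
Product: 15 (R)-4-(benzyloxy)-2-methyl-2-(triethylsilyloxy)butanoic acid, via bis-silylated acid 14 (not isolated)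
Conditions: Et3SiOTf, 2,6-lutidine, CH2Cl2, −78 → 0 °C; then MeOH/H2O, rt
Reagents that add atoms: triethylsilyl triflate, CC[Si](CC)(CC)OS(=O)(=O)C(F)(F)F
Why: The silyl triflate silylates both the tertiary hydroxyl and the carboxyl, and the far more labile silyl ester is then solvolysed selectively to leave the C10 triethylsilyl ether.

Step 10
Reactants: 15 (R)-4-(benzyloxy)-2-methyl-2-(triethylsilyloxy)butanoic acid
Product: 16 (R)-4-(benzyloxy)-2-methyl-2-(triethylsilyloxy)butanoyl fluoride
Conditions: cyanuric fluoride, pyridine, CH2Cl2, −20 → 0 °C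
Reagents that add atoms: cyanuric fluoride, Fc1nc(F)nc(F)n1
Why: Deoxyfluorination of the acid with cyanuric fluoride gives the acyl fluoride, a small and hydrolytically tolerant acyl donor that carries the tertiary silyl ether unchanged.

Step 11
Reactants: 8 (S)-2-methyl-1-(triisopropylsilyloxy)pent-4-en-2-ol; 16 (R)-4-(benzyloxy)-2-methyl-2-(triethylsilyloxy)butanoyl fluoride
Product: 18 (S)-2-methyl-1-(triisopropylsilyloxy)pent-4-en-2-yl (R)-4-(benzyloxy)-2-methyl-2-(triethylsilyloxy)butanoate, via lithium alkoxide 17 (not isolated)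
Conditions: n-BuLi, THF, −78 °C; then 16, −78 → 0 °C
Reagents that add atoms: none
Why: Acylation of a lithium tert-alkoxide by an acyl fluoride, in which the compact C(=O)F group and the strong Li–F bond should overcome the hindrance of both neopentyl-type partners, while the bulky triisopropylsilyl ether is not expected to migrate to the neighbouring alkoxide.

Step 12
Reactants: 18 (S)-2-methyl-1-(triisopropylsilyloxy)pent-4-en-2-yl (R)-4-(benzyloxy)-2-methyl-2-(triethylsilyloxy)butanoate
Product: 19 (2S)-5-[(2R)-4-(benzyloxy)-2-(triethylsilyloxy)butan-2-yl]-2-methyl-2-[(triisopropylsilyloxy)methyl]-2,3-dihydrofuran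
Conditions: TiCl4, TMEDA, Zn, PbCl2 (cat.), CH3CHBr2, THF/CH2Cl2, 0 → 65 °C; aqueous K2CO3 work-up
Reagents that add atoms: none
Why: The reduced titanium ethylidene made from TiCl4, TMEDA, Zn, PbCl2 and CH3CHBr2 should first exchange alkylidenes with the unhindered terminal alkene of 18 (titanacyclobutane, loss of propene), which places titanium on C2. The C2 alkylidene should then add across the ester carbonyl C1 to an oxatitanacyclobutane, whose cycloreversion expels a titanium oxo species and leaves C1=C2 inside the new ring. The closest known reaction type is the Takai–Utimoto alkylidenation used as an olefinic ester cyclisation to cyclic enol ethers, a carbonyl–olefin metathesis related to Tebbe methylenation followed by ring-closing metathesis. The five-membered ring O–C1=C2–C3–C4 closes by 5-exo attack of the alkylidene carbon C2 on the ester carbonyl, and C1–C2 is the only new skeletal bond. No stereocentre is formed, and the existing quaternary centres C4 and C10 cannot epimerise under these non-acidic conditions. The step needs cyclisation to win over plain ethylidenation of the ester, which the exposed allyl terminus and the doubly shielded carbonyl (tertiary alkoxy side, quaternary silyloxy acyl side) should secure, and the basic work-up protects the enol ether.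

Step 13
Reactants: 19 (2S)-5-[(2R)-4-(benzyloxy)-2-(triethylsilyloxy)butan-2-yl]-2-methyl-2-[(triisopropylsilyloxy)methyl]-2,3-dihydrofuran
Product: 20 (2R)-4-(benzyloxy)-2-[(5S)-5-(hydroxymethyl)-5-methyl-4,5-dihydrofuran-2-yl]butan-2-ol
Conditions: Bu4NF, THF, 0 °C → rt
Reagents that add atoms: none
Why: Fluoride cleaves both silyl ethers now that no ester is left to suffer acyl migration; the exchange is made because the neopentyl triisopropylsilyl ether that secured step 11 could not later be removed beside the C13 silyl ether.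

Step 14
Reactants: 20 (2R)-4-(benzyloxy)-2-[(5S)-5-(hydroxymethyl)-5-methyl-4,5-dihydrofuran-2-yl]butan-2-ol
Product: 21 (2S)-5-[(2R)-4-(benzyloxy)-2-(triethylsilyloxy)butan-2-yl]-2-methyl-2-[(triethylsilyloxy)methyl]-2,3-dihydrofuran
Conditions: Et3SiOTf, 2,6-lutidine, CH2Cl2, −78 → 0 °C
Reagents that add atoms: triethylsilyl triflate, CC[Si](CC)(CC)OS(=O)(=O)C(F)(F)F
Why: The silyl triflate with a hindered pyridine base silylates the primary and the tertiary hydroxyl alike under basic conditions that suit the enol ether, giving a primary C5 ether that is far more labile than the tertiary C10 ether.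

Step 15
Reactants: 21 (2S)-5-[(2R)-4-(benzyloxy)-2-(triethylsilyloxy)butan-2-yl]-2-methyl-2-[(triethylsilyloxy)methyl]-2,3-dihydrofuran
Product: 22 (3R)-3-{(5S)-5-methyl-5-[(triethylsilyloxy)methyl]-4,5-dihydrofuran-2-yl}-3-(triethylsilyloxy)butan-1-ol
Conditions: lithium 4,4′-di-tert-butylbiphenylide, THF, −78 °C; then H2O
Reagents that add atoms: none
Why: Reductive debenzylation by the arene radical anion (single-electron cleavage of the benzylic C–O bond) at −78 °C spares silyl ethers and the unconjugated, electron-rich enol ether, and no reducible carbonyl is present at this stage.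

Step 16
Reactants: 22 (3R)-3-{(5S)-5-methyl-5-[(triethylsilyloxy)methyl]-4,5-dihydrofuran-2-yl}-3-(triethylsilyloxy)butan-1-ol
Product: 23 (3R)-3-{(5S)-5-methyl-5-[(triethylsilyloxy)methyl]-4,5-dihydrofuran-2-yl}-3-(triethylsilyloxy)butanal
Conditions: Dess–Martin periodinane, NaHCO3, CH2Cl2, 0 °C
Reagents that add atoms: none
Why: Buffered Dess–Martin oxidation converts the primary C8 alcohol into the aldehyde under non-acidic conditions, and the silylated β-oxygen cannot undergo retro-aldol cleavage.

Step 17
Reactants: 24 tetronic acid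
Product: 25 4-bromo-2-oxo-2,5-dihydrofuran-3-carbaldehyde
Conditions: PBr3, DMF, CHCl3, 0 → 60 °C; then ice, aqueous NaOAc
Reagents that add atoms: N,N-dimethylformamide, CN(C)C=O; phosphorus tribromide, BrP(Br)Br; water, O
Why: Vilsmeier–Haack–Arnold haloformylation of a cyclic β-dicarbonyl compound, in which the bromoiminium salt formylates the nucleophilic carbon (the future C11, giving C13) and converts the enol hydroxyl into the vinylic bromide at the future C7, as is known for 4-hydroxycoumarin.

Step 18
Reactants: 25 4-bromo-2-oxo-2,5-dihydrofuran-3-carbaldehyde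
Product: 26 4-bromo-3-(hydroxymethyl)furan-2(5H)-one
Conditions: NaBH4, CeCl3·7H2O, MeOH, −78 °C
Reagents that add atoms: none
Why: Luche reduction, in which the cerium-activated aldehyde should be reduced 1,2 well before hydride addition–elimination at the β-bromo enoate.

Step 19
Reactants: 26 4-bromo-3-(hydroxymethyl)furan-2(5H)-one
Product: 27 4-bromo-3-[(tert-butyldiphenylsilyloxy)methyl]furan-2(5H)-one
Conditions: tBuPh2SiCl, imidazole, CH2Cl2, 0 °C
Reagents that add atoms: tert-butyldiphenylsilyl chloride, CC(C)(C)[Si](Cl)(c1ccccc1)c1ccccc1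
Why: Silylation of the primary allylic alcohol with a bulky silyl group whose silanolate is a poor leaving group, so that the C13 oxygen is not expelled from the dienolate or silyloxyfuran formed in step 26.

Step 20
Reactants: 23 (3R)-3-{(5S)-5-methyl-5-[(triethylsilyloxy)methyl]-4,5-dihydrofuran-2-yl}-3-(triethylsilyloxy)butanal; 27 4-bromo-3-[(tert-butyldiphenylsilyloxy)methyl]furan-2(5H)-one
Product: 28 3-[(tert-butyldiphenylsilyloxy)methyl]-4-{(3R)-1-hydroxy-3-[(5S)-5-methyl-5-(triethylsilyloxymethyl)-4,5-dihydrofuran-2-yl]-3-(triethylsilyloxy)butyl}furan-2(5H)-one (both C8 epimers)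
Conditions: CrCl2 (excess), NiCl2 (cat.), DMSO/THF, rt
Reagents that add atoms: none
Why: Nozaki–Hiyama–Kishi coupling, in which zerovalent nickel inserts into the activated vinylic C–Br bond and transmetalation gives an alkenyl species of trivalent chromium that adds chemoselectively to the aldehyde and tolerates the lactone and silyl ethers; the new C8 centre is not controlled here and both epimers are taken on.

Step 21
Reactants: 28 C8 carbinol (both epimers)
Product: 29 3-[(tert-butyldiphenylsilyloxy)methyl]-4-{(3R)-3-[(5S)-5-methyl-5-(triethylsilyloxymethyl)-4,5-dihydrofuran-2-yl]-3-(triethylsilyloxy)butanoyl}furan-2(5H)-one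
Conditions: Dess–Martin periodinane, NaHCO3, CH2Cl2, 0 °C
Reagents that add atoms: none
Why: Buffered Dess–Martin oxidation of the allylic alcohol erases the uncontrolled C8 centre and gives the 4-acylbutenolide ketone.

Step 22
Reactants: 29 C8 ketone
Product: 30 3-[(tert-butyldiphenylsilyloxy)methyl]-4-{(1S,3R)-1-hydroxy-3-[(5S)-5-methyl-5-(triethylsilyloxymethyl)-4,5-dihydrofuran-2-yl]-3-(triethylsilyloxy)butyl}furan-2(5H)-one
Conditions: (R)-2-methyl-CBS-oxazaborolidine (B-methyl oxazaborolidine from (R)-diphenylprolinol), catecholborane, toluene, −78 °C; MeOH quench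
Reagents that add atoms: none
Why: Corey–Bakshi–Shibata reduction, in which the ketone should bind to the (R)-catalyst with the fully substituted alkenyl carbon C7 as the large group and the C9 methylene as the small one, so that hydride from catecholborane is delivered to the face that gives the 8S carbinol (reagent control), while the low temperature and the mild borane spare the enol ether.

Step 23
Reactants: 30 (8S) carbinol
Product: 31 (1S,3R)-1-{4-[(tert-butyldiphenylsilyloxy)methyl]-5-oxo-2,5-dihydrofuran-3-yl}-3-[(5S)-5-methyl-5-(triethylsilyloxymethyl)-4,5-dihydrofuran-2-yl]-3-(triethylsilyloxy)butyl methacrylate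
Conditions: methacrylic anhydride, Et3N, DMAP (cat.), CH2Cl2, 0 °C
Reagents that add atoms: methacrylic anhydride, C=C(C)C(=O)OC(=O)C(C)=C
Why: DMAP-catalysed acylation of the secondary alcohol installs the ester of the target at once, so that no extra protecting group is needed before the C5 alcohol is oxidised.

Step 24
Reactants: 31 C8 methacrylate with C5 triethylsilyl ether
Product: 32 (1S,3R)-1-{4-[(tert-butyldiphenylsilyloxy)methyl]-5-oxo-2,5-dihydrofuran-3-yl}-3-[(5S)-5-(hydroxymethyl)-5-methyl-4,5-dihydrofuran-2-yl]-3-(triethylsilyloxy)butyl methacrylate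
Conditions: HF·pyridine, pyridine, THF, 0 °C
Reagents that add atoms: none
Why: Buffered HF·pyridine should cleave the primary triethylsilyl ether much faster than the tertiary triethylsilyl and the tert-butyldiphenylsilyl ethers, and the pyridine buffer protects the enol ether and the esters.

Step 25
Reactants: 32 C5 alcohol
Product: 33 (1S,3R)-1-{4-[(tert-butyldiphenylsilyloxy)methyl]-5-oxo-2,5-dihydrofuran-3-yl}-3-[(5S)-5-formyl-5-methyl-4,5-dihydrofuran-2-yl]-3-(triethylsilyloxy)butyl methacrylate
Conditions: Dess–Martin periodinane, NaHCO3, CH2Cl2, 0 °C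
Reagents that add atoms: none
Why: Buffered Dess–Martin oxidation gives the α-quaternary, non-enolisable C5 aldehyde, all other oxygens being silylated or acylated.

Step 26
Reactants: 33 C5 aldehyde
Product: 36 macrocyclic γ-ylidenebutenolide (4S,8S,10R,5E) with C8 methacrylate, C10 triethylsilyl ether and C13 tert-butyldiphenylsilyl ether, via silyloxyfuran 34 (not isolated), via silyl aldol macrocycle 35 (not isolated)
Conditions: tBuMe2SiOTf, iPr2NEt, CH2Cl2 (about 1 mM), −78 → 0 °C; then DBU, 0 °C → rt
Reagents that add atoms: none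
Why: One-pot vinylogous Mukaiyama aldol condensation, in which soft enolisation at C6 gives the aromatic 2-silyloxyfuran that attacks the silyl-triflate-activated C5 aldehyde through its γ-carbon C6 to close the ten-membered carbocycle, after which DBU removes the C6 hydrogen and expels the C5 silanolate (E1cB); the ring forces C4 and C7 onto the same side of the new C5=C6 bond, as in the target, and the transient centres at C5 and C6 are destroyed.

Step 27
Reactants: 36 macrocyclic γ-ylidenebutenolide
Product: 37 (4S,8S,10R,5E)-macrocyclic diol with free C10 and C13 hydroxyls and C8 methacrylate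
Conditions: Bu4NF, AcOH, THF, 0 °C → rt
Reagents that add atoms: none
Why: Acetic-acid-buffered fluoride removes the primary tert-butyldiphenylsilyl ether and the tertiary triethylsilyl ether without base-induced acyl migration or opening of the butenolide.

Step 28
Reactants: 37 macrocyclic diol
Product: 38 CNP0394509.2
Conditions: Ac2O, pyridine, CH2Cl2, 0 °C
Reagents that add atoms: acetic anhydride, CC(=O)OC(C)=O
Why: Acetylation in pyridine without an acyl-transfer catalyst should acylate only the primary allylic C13 hydroxyl and leave the tertiary C10 hydroxyl free, which gives the target.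

**Compound list**

1 | (R)-lactic acid | C[C@@H](O)C(=O)O | starting material
2 | pivalaldehyde | CC(C)(C)C=O | starting material
3 | (2R,5R)-2-tert-butyl-5-methyl-1,3-dioxolan-4-one (cis) | O=C1O[C@H](C(C)(C)C)O[C@@H]1C | intermediate
4 | allyl bromide | C=CCBr | starting material
5 | lithium enolate of 3 | [Li]OC1=C(C)O[C@@H](C(C)(C)C)O1 | intermediate (not isolated)
6 | (2R,5S)-5-allyl-2-tert-butyl-5-methyl-1,3-dioxolan-4-one | O=C1O[C@H](C(C)(C)C)O[C@@]1(C)CC=C | intermediate
7 | (S)-2-methylpent-4-ene-1,2-diol | C=CC[C@@](C)(CO)O | intermediate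
8 | (S)-2-methyl-1-(triisopropylsilyloxy)pent-4-en-2-ol | C=CC[C@@](C)(CO[Si](C(C)C)(C(C)C)C(C)C)O | intermediate
9 | (R)-citramalic acid | OC(=O)C[C@@](C)(O)C(=O)O | starting material
10 | 2-[(4R)-2,2,4-trimethyl-5-oxo-1,3-dioxolan-4-yl]acetic acid | OC(=O)C[C@@]1(C)OC(C)(C)OC1=O | intermediate
11 | (5R)-5-(2-hydroxyethyl)-2,2,5-trimethyl-1,3-dioxolan-4-one | OCC[C@@]1(C)OC(C)(C)OC1=O | intermediate
12 | (5R)-5-[2-(benzyloxy)ethyl]-2,2,5-trimethyl-1,3-dioxolan-4-one | C(OCC[C@@]1(C)OC(C)(C)OC1=O)c1ccccc1 | intermediate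
13 | (R)-4-(benzyloxy)-2-hydroxy-2-methylbutanoic acid | OC(=O)[C@](C)(O)CCOCc1ccccc1 | intermediate
14 | triethylsilyl (R)-4-(benzyloxy)-2-methyl-2-(triethylsilyloxy)butanoate | CC[Si](CC)(CC)OC(=O)[C@](C)(O[Si](CC)(CC)CC)CCOCc1ccccc1 | intermediate (not isolated)
15 | (R)-4-(benzyloxy)-2-methyl-2-(triethylsilyloxy)butanoic acid | OC(=O)[C@](C)(O[Si](CC)(CC)CC)CCOCc1ccccc1 | intermediate
16 | (R)-4-(benzyloxy)-2-methyl-2-(triethylsilyloxy)butanoyl fluoride | FC(=O)[C@](C)(O[Si](CC)(CC)CC)CCOCc1ccccc1 | intermediate
17 | lithium alkoxide of 8 | C=CC[C@@](C)(CO[Si](C(C)C)(C(C)C)C(C)C)O[Li] | intermediate (not isolated)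
18 | (S)-2-methyl-1-(triisopropylsilyloxy)pent-4-en-2-yl (R)-4-(benzyloxy)-2-methyl-2-(triethylsilyloxy)butanoate (key-step precursor) | C=CC[C@@](C)(CO[Si](C(C)C)(C(C)C)C(C)C)OC(=O)[C@](C)(O[Si](CC)(CC)CC)CCOCc1ccccc1 | intermediate
19 | (2S)-5-[(2R)-4-(benzyloxy)-2-(triethylsilyloxy)butan-2-yl]-2-methyl-2-[(triisopropylsilyloxy)methyl]-2,3-dihydrofuran (key-step product) | C(OCC[C@@](C)(O[Si](CC)(CC)CC)C1=CC[C@@](C)(CO[Si](C(C)C)(C(C)C)C(C)C)O1)c1ccccc1 | intermediate
20 | (2R)-4-(benzyloxy)-2-[(5S)-5-(hydroxymethyl)-5-methyl-4,5-dihydrofuran-2-yl]butan-2-ol | C(OCC[C@@](C)(O)C1=CC[C@@](C)(CO)O1)c1ccccc1 | intermediate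
21 | (2S)-5-[(2R)-4-(benzyloxy)-2-(triethylsilyloxy)butan-2-yl]-2-methyl-2-[(triethylsilyloxy)methyl]-2,3-dihydrofuran | C(OCC[C@@](C)(O[Si](CC)(CC)CC)C1=CC[C@@](C)(CO[Si](CC)(CC)CC)O1)c1ccccc1 | intermediate
22 | (3R)-3-{(5S)-5-methyl-5-[(triethylsilyloxy)methyl]-4,5-dihydrofuran-2-yl}-3-(triethylsilyloxy)butan-1-ol | OCC[C@@](C)(O[Si](CC)(CC)CC)C1=CC[C@@](C)(CO[Si](CC)(CC)CC)O1 | intermediate
23 | (3R)-3-{(5S)-5-methyl-5-[(triethylsilyloxy)methyl]-4,5-dihydrofuran-2-yl}-3-(triethylsilyloxy)butanal | O=CC[C@@](C)(O[Si](CC)(CC)CC)C1=CC[C@@](C)(CO[Si](CC)(CC)CC)O1 | intermediate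
24 | tetronic acid (4-hydroxyfuran-2(5H)-one) | OC1=CC(=O)OC1 | starting material
25 | 4-bromo-2-oxo-2,5-dihydrofuran-3-carbaldehyde | O=CC1=C(Br)COC1=O | intermediate
26 | 4-bromo-3-(hydroxymethyl)furan-2(5H)-one | OCC1=C(Br)COC1=O | intermediate
27 | 4-bromo-3-[(tert-butyldiphenylsilyloxy)methyl]furan-2(5H)-one | CC(C)(C)[Si](OCC1=C(Br)COC1=O)(c1ccccc1)c1ccccc1 | intermediate
28 | C8 carbinol, both C8 epimers (butenolide joined through C7 to C8; C5 and C10 triethylsilyl ethers; C13 tert-butyldiphenylsilyl ether) | OC(C[C@@](C)(O[Si](CC)(CC)CC)C1=CC[C@@](C)(CO[Si](CC)(CC)CC)O1)C1=C(CO[Si](c2ccccc2)(c2ccccc2)C(C)(C)C)C(=O)OC1 | intermediate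
29 | C8 ketone (4-acylbutenolide) | O=C(C[C@@](C)(O[Si](CC)(CC)CC)C1=CC[C@@](C)(CO[Si](CC)(CC)CC)O1)C1=C(CO[Si](c2ccccc2)(c2ccccc2)C(C)(C)C)C(=O)OC1 | intermediate
30 | (8S) carbinol, (1S,3R) in the butyl chain | O[C@@H](C[C@@](C)(O[Si](CC)(CC)CC)C1=CC[C@@](C)(CO[Si](CC)(CC)CC)O1)C1=C(CO[Si](c2ccccc2)(c2ccccc2)C(C)(C)C)C(=O)OC1 | intermediate
31 | (8S) methacrylate with C5 triethylsilyl ether | C=C(C)C(=O)O[C@@H](C[C@@](C)(O[Si](CC)(CC)CC)C1=CC[C@@](C)(CO[Si](CC)(CC)CC)O1)C1=C(CO[Si](c2ccccc2)(c2ccccc2)C(C)(C)C)C(=O)OC1 | intermediate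
32 | (8S) methacrylate with free C5 alcohol | C=C(C)C(=O)O[C@@H](C[C@@](C)(O[Si](CC)(CC)CC)C1=CC[C@@](C)(CO)O1)C1=C(CO[Si](c2ccccc2)(c2ccccc2)C(C)(C)C)C(=O)OC1 | intermediate
33 | (8S) methacrylate with C5 aldehyde | C=C(C)C(=O)O[C@@H](C[C@@](C)(O[Si](CC)(CC)CC)C1=CC[C@@](C)(C=O)O1)C1=C(CO[Si](c2ccccc2)(c2ccccc2)C(C)(C)C)C(=O)OC1 | intermediate
34 | 2-(tert-butyldimethylsilyloxy)furan form of 33 | C=C(C)C(=O)O[C@@H](C[C@@](C)(O[Si](CC)(CC)CC)C1=CC[C@@](C)(C=O)O1)c1coc(O[Si](C)(C)C(C)(C)C)c1CO[Si](c1ccccc1)(c1ccccc1)C(C)(C)C | intermediate (not isolated)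
35 | aldol macrocycle with C5 tert-butyldimethylsilyl ether (C5/C6 mixture; 4S,8S,10R) | C=C(C)C(=O)O[C@H]1C[C@@](C)(O[Si](CC)(CC)CC)C2=CC[C@@](C)(C(O[Si](C)(C)C(C)(C)C)C3OC(=O)C(CO[Si](c4ccccc4)(c4ccccc4)C(C)(C)C)=C31)O2 | intermediate (not isolated)
36 | macrocyclic γ-ylidenebutenolide (4S,8S,10R,5E): ten-membered carbocycle C1–C10 bridged by oxygen between C1 and C4, butenolide fused at C6/C7; C8 methacrylate, C10 triethylsilyl ether, C13 tert-butyldiphenylsilyl ether | C=C(C)C(=O)O[C@H]1C[C@@](C)(O[Si](CC)(CC)CC)C2=CC[C@@](C)(/C=C3/OC(=O)C(CO[Si](c4ccccc4)(c4ccccc4)C(C)(C)C)=C31)O2 | intermediate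
37 | macrocyclic diol (4S,8S,10R,5E): C8 methacrylate, free C10 and C13 hydroxyls | C=C(C)C(=O)O[C@H]1C[C@@](C)(O)C2=CC[C@@](C)(/C=C3/OC(=O)C(CO)=C31)O2 | intermediate
38 | CNP0394509.2 (4S,8S,10R,5E): C8 methacrylate, C10 hydroxyl, C13 acetate | C=C(C)C(=O)O[C@H]1C[C@@](C)(O)C2=CC[C@@](C)(/C=C3/OC(=O)C(COC(C)=O)=C31)O2 | target

**Step count and risk**

Total step count: 28. Longest linear sequence: 21 steps, from (R)-citramalic acid 9 (steps 5–16 and 20–28).

Most likely to fail, step 12. Intermolecular ethylidenation of the ester may outrun alkylidene exchange at the alkene, or the C2 titanium alkylidene may fail to engage the shielded carbonyl, so that acyclic ethylidene enol ether or unchanged ester is obtained. The fallback closes the ring in two known stages and sets out from ester 18. Petasis methylenation with Cp2TiMe2 (toluene, 70 °C) should give the acyclic 1-alkoxyvinyl ether F1. Ring-closing olefin metathesis of its enol-ether alkene with the allyl terminus, with loss of ethene, then forms C1=C2; the catalyst is the Schrock catalyst Mo(=CHCMe2Ph)(=N-2,6-iPr2C6H3)[OCMe(CF3)2]2 in benzene at 60 °C, or the second-generation Grubbs catalyst RuCl2(=CHPh)(PCy3)(H2IMes). The fallback comes back to the route at dihydrofuran 19.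

Second, step 26. Intermolecular aldol oligomerisation may replace the transannular closure, the C13 silyloxy group may ionise from the silyloxyfuran, or C8 may epimerise through the extended dienolate under DBU. The fallback reverses the order of the two butenolide bonds, so that the ring is closed by the nickel/chromium reaction; it sets out from alcohol 22.
- tBuMe2SiCl and imidazole should give the C8 tert-butyldimethylsilyl ether F2.
- Buffered HF·pyridine should remove only the primary triethylsilyl group to give the C5 alcohol F3, and Dess–Martin oxidation gives the C5 aldehyde F4.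
- Bromobutenolide 27 is converted in the same flask (tBuMe2SiOTf, iPr2NEt, CH2Cl2, −78 °C) into its 2-silyloxyfuran F5. This adds to F4 in an intermolecular vinylogous Mukaiyama aldol reaction to give the C5-silyloxy adduct F6, a C5/C6 mixture whose two centres are later destroyed.
- Buffered HF·pyridine should free the unhindered primary C8 alcohol F7 beside the hindered secondary silyl ether, the tert-butyldiphenylsilyl ether and the tertiary triethylsilyl ether. Dess–Martin oxidation then gives the C8 aldehyde F8.
- Intramolecular Nozaki–Hiyama–Kishi coupling (CrCl2, NiCl2 cat., DMSO/THF, high dilution) closes C7–C8 to the ten-membered carbinol F9.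
- Dess–Martin oxidation gives the macrocyclic ketone F10, and CBS reduction as in step 22 gives the 8S carbinol F11.
- Methacrylation as in step 23 gives 35, now isolated, where the fallback comes back to the route; the DBU stage of step 26 then leads to 36.

Third, step 22. Facial selectivity may be poor because the C9 methylene carries a quaternary carbon and may not behave as the small group, and conjugate reduction of the ene-dione may compete. The fallback avoids the ketone and sets out from the epimer mixture 28, whose C8 epimers are separated by chromatography. The 8S epimer is 30 and continues through step 23. The 8R epimer F12 is esterified with inversion by a Mitsunobu reaction with methacrylic acid (PPh3, diisopropyl azodicarboxylate, toluene, 0 °C), which comes back to the route at methacrylate 31.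

**Further compounds**

F1 | step 12 | acyclic 1-alkoxyvinyl ether from methylenation of 18 | C=CC[C@@](C)(CO[Si](C(C)C)(C(C)C)C(C)C)OC(=C)[C@](C)(O[Si](CC)(CC)CC)CCOCc1ccccc1
F2 | step 26 | C8 tert-butyldimethylsilyl ether of 22 | CC(C)(C)[Si](C)(C)OCC[C@@](C)(O[Si](CC)(CC)CC)C1=CC[C@@](C)(CO[Si](CC)(CC)CC)O1
F3 | step 26 | C5 alcohol with C8 tert-butyldimethylsilyl ether | CC(C)(C)[Si](C)(C)OCC[C@@](C)(O[Si](CC)(CC)CC)C1=CC[C@@](C)(CO)O1
F4 | step 26 | C5 aldehyde with C8 tert-butyldimethylsilyl ether | CC(C)(C)[Si](C)(C)OCC[C@@](C)(O[Si](CC)(CC)CC)C1=CC[C@@](C)(C=O)O1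
F5 | step 26 | 2-(tert-butyldimethylsilyloxy)furan from 27 | CC(C)(C)[Si](C)(C)Oc1occ(Br)c1CO[Si](c1ccccc1)(c1ccccc1)C(C)(C)C
F6 | step 26 | intermolecular aldol adduct, C5 tert-butyldimethylsilyl ether, bromobutenolide (C5/C6 mixture) | CC(C)(C)[Si](C)(C)OCC[C@@](C)(O[Si](CC)(CC)CC)C1=CC[C@@](C)(C(O[Si](C)(C)C(C)(C)C)C2OC(=O)C(CO[Si](c3ccccc3)(c3ccccc3)C(C)(C)C)=C2Br)O1
F7 | step 26 | C8 alcohol of the aldol adduct | OCC[C@@](C)(O[Si](CC)(CC)CC)C1=CC[C@@](C)(C(O[Si](C)(C)C(C)(C)C)C2OC(=O)C(CO[Si](c3ccccc3)(c3ccccc3)C(C)(C)C)=C2Br)O1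
F8 | step 26 | C8 aldehyde of the aldol adduct | O=CC[C@@](C)(O[Si](CC)(CC)CC)C1=CC[C@@](C)(C(O[Si](C)(C)C(C)(C)C)C2OC(=O)C(CO[Si](c3ccccc3)(c3ccccc3)C(C)(C)C)=C2Br)O1
F9 | step 26 | macrocyclic C8 carbinol (C8 epimers) | OC1C[C@@](C)(O[Si](CC)(CC)CC)C2=CC[C@@](C)(C(O[Si](C)(C)C(C)(C)C)C3OC(=O)C(CO[Si](c4ccccc4)(c4ccccc4)C(C)(C)C)=C31)O2
F10 | step 26 | macrocyclic C8 ketone | O=C1C[C@@](C)(O[Si](CC)(CC)CC)C2=CC[C@@](C)(C(O[Si](C)(C)C(C)(C)C)C3OC(=O)C(CO[Si](c4ccccc4)(c4ccccc4)C(C)(C)C)=C31)O2
F11 | step 26 | macrocyclic (8S) carbinol | O[C@H]1C[C@@](C)(O[Si](CC)(CC)CC)C2=CC[C@@](C)(C(O[Si](C)(C)C(C)(C)C)C3OC(=O)C(CO[Si](c4ccccc4)(c4ccccc4)C(C)(C)C)=C31)O2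
F12 | step 22 | (8R) epimer of 30 | O[C@H](C[C@@](C)(O[Si](CC)(CC)CC)C1=CC[C@@](C)(CO[Si](CC)(CC)CC)O1)C1=C(CO[Si](c2ccccc2)(c2ccccc2)C(C)(C)C)C(=O)OC1
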